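**Strategy.** The chroman is traced back to a lactone: ring A, O1 and C2–C4 of caraganin C are 7-methoxycoumarin (1) once C2 is read as a carbonyl carbon, which makes C4 the electrophilic β-carbon for the styryl unit and C3 the enolate α-carbon for the benzyl unit. A single rhodium/chiral-diene conjugate alkenylation with in-flask benzylation of the resulting boron enolate forms C4–Cα and C3–CH2 and sets C4 and C3 trans; no ring is closed. Its precursors are flat coumarin 1, an (E)-styryl-9-BBN reagent and a 4-silyloxybenzyl bromide. The C2 aryl group is then added at the lactol stage and the pyran ring is re-closed by a stereoconvergent cationic etherification.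

Key step: step 5

Assumption: the (S,S)-antipode of the diene ligand is taken to deliver the alkenyl group to the Re face of C4, by analogy with aryl transfer to cyclic enones and coumarins; the sense would be checked on lactone 10 and the (R,R)-ligand used if it proves opposite.

TBS = tert-butyldimethylsilyl throughout.

**Step 1**
Reactants: 2 4-ethynylphenol
Product: 3 tert-butyl(4-ethynylphenoxy)dimethylsilane
Conditions: TBSCl (1.1 equiv), imidazole (2.0 equiv), DMF, 0 °C → rt
Reagents that add atoms: tert-butyldimethylsilyl chloride (TBSCl), CC(C)(C)[Si](C)(C)Cl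
Why: Imidazole-promoted silylation of the phenol leaves the terminal alkyne untouched, and the aryl silyl ether should tolerate the borane, n-BuLi at −78 °C, i-Bu2AlH and the Grignard reagent used later.

**Step 2**
Reactants: 3 tert-butyl(4-ethynylphenoxy)dimethylsilane
Product: 4 9-[(E)-2-{4-[(TBS)oxy]phenyl}ethenyl]-9-borabicyclo[3.3.1]nonane
Conditions: (9-BBN-H)2 (0.5 equiv), 3 (1.3 equiv), THF, 0 °C → rt; excess 3 stripped at 0.05 mbar, 70 °C; kept as a toluene solution under Ar
Reagents that add atoms: 9-borabicyclo[3.3.1]nonane (9-BBN-H, used as its dimer), B1C2CCCC1CCC2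
Why: Syn, anti-Markovnikov hydroboration of the arylalkyne puts boron on the terminal carbon and fixes the (E) geometry; the alkyne is kept in excess because a terminal alkyne can otherwise take up a second B–H to give a geminal diborylalkane.

**Step 3**
Reactants: 5 4-[(TBS)oxy]benzaldehyde
Product: 6 {4-[(TBS)oxy]phenyl}methanol
Conditions: NaBH4 (0.5 equiv), THF/MeOH, 0 °C, short reaction time; NH4Cl (aq)
Reagents that add atoms: none
Why: Borohydride reduction of the aldehyde to the benzylic alcohol, with low temperature and short contact time sparing the aryl silyl ether from methanolysis.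

**Step 4**
Reactants: 6 {4-[(TBS)oxy]phenyl}methanol
Product: 7 [4-(bromomethyl)phenoxy](tert-butyl)dimethylsilane (4-TBSO-benzyl bromide)
Conditions: CBr4 (1.2 equiv), PPh3 (1.2 equiv), CH2Cl2, 0 °C; hexane trituration, short silica plug; used at once
Reagents that add atoms: carbon tetrabromide, BrC(Br)(Br)Br
Why: Appel reaction, in which bromide displaces the alkoxyphosphonium ion under neutral conditions, which suits this ionisation-prone para-oxygenated benzylic bromide.

**Step 5**
Reactants: 1 7-methoxycoumarin; 4 9-[(E)-2-{4-[(TBS)oxy]phenyl}ethenyl]-9-borabicyclo[3.3.1]nonane; 7 4-TBSO-benzyl bromide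
Product: 10 (3R,4R)-3-{4-[(TBS)oxy]benzyl}-7-methoxy-4-[(E)-2-{4-[(TBS)oxy]phenyl}ethenyl]chroman-2-one, via boron enolate 8 (not isolated), via lithium borate enolate 9 (not isolated)
Conditions: [RhCl(C2H4)2]2 (1.5 mol%), (1S,4S)-2,5-diphenylbicyclo[2.2.2]octa-2,5-diene [(S,S)-Ph-bod*] (3.3 mol%), KOMe (5 mol%), 4 (1.2 equiv), toluene, 50 °C; then THF, n-BuLi (1.2 equiv), −78 °C; then 7 (1.5 equiv), −78 → 0 °C; NH4Cl (aq)
Reagents that add atoms: none
Why: Methoxide starts the cycle by turning the chlororhodium diene complex into an alkenylrhodium species through boron-to-rhodium transmetallation; this adds across C3=C4 of 1 (C4–Cα bond), and the oxa-π-allyl rhodium enolate is taken over by a second molecule of 4, which releases boron enolate 8 and the next alkenylrhodium because no proton source is present. n-BuLi then converts 8 into borate 9, whose C3 attacks bromide 7 in an SN2 alkylation (C3–CH2 bond). The closest known chemistry is the rhodium-catalysed asymmetric 1,4-addition of organoboron reagents to coumarins together with its 9-BBN variant on cyclic enones, in which the chiral boron enolate is alkylated through its borate; alkenyl transfer to a coumarin is the least exercised pairing. No ring is closed. C4 is set by the chiral diene on rhodium, which exposes the Re face of C4 to the alkenyl group, and C3 by the substrate, since the electrophile enters the planar enolate anti to the pseudoaxial C4 styryl group to give the 3,4-trans lactone, which should also be the more stable epimer. The step needs 1,4- over 1,2-addition and a single C-alkylation; the soft alkenylrhodium nucleophile secures the first, and the second follows because the carbonyl group is masked as an enolate before n-BuLi is added and the tertiary C3–H of 10 is hindered towards a further deprotonation.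

**Step 6**
Reactants: 10 (3R,4R)-3-{4-[(TBS)oxy]benzyl}-7-methoxy-4-[(E)-2-{4-[(TBS)oxy]phenyl}ethenyl]chroman-2-one
Product: 11 (3R,4R)-3-{4-[(TBS)oxy]benzyl}-7-methoxy-4-[(E)-2-{4-[(TBS)oxy]phenyl}ethenyl]chroman-2-ol (both C2 anomers)
Conditions: i-Bu2AlH (1.15 equiv), CH2Cl2, −78 °C; KNaC4H4O6 (aq)
Reagents that add atoms: none
Why: Partial reduction of the aryl lactone stops at the lactol because the aluminium hemiacetal formed at −78 °C does not collapse until work-up, and in the absence of base C3 and C4 should not be disturbed.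

**Step 7**
Reactants: 11 the chroman-2-ol from step 6; 12 1-bromo-2,4-dimethoxybenzene
Product: 14 (2R,3R,4E)-2-{4-[(TBS)oxy]benzyl}-5-{4-[(TBS)oxy]phenyl}-1-(2,4-dimethoxyphenyl)-3-(2-hydroxy-4-methoxyphenyl)pent-4-en-1-ol (both C1 epimers), via 2,4-dimethoxyphenylmagnesium bromide 13 (not isolated)
Conditions: 12 (3.0 equiv), Mg, THF, 45 °C; then 11, THF, 0 °C → rt; NH4Cl (aq)
Reagents that add atoms: none
Why: Grignard addition to the ring-opened hydroxy-aldehyde tautomer of the lactol (the first equivalent of 13 deprotonates and opens it) is a standard lactol-to-diol opening, and the configuration of the new carbinol carbon is immaterial because step 8 is stereoconvergent.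

**Step 8**
Reactants: 14 the diol from step 7
Product: 15 (2R,3R,4R)-3-{4-[(TBS)oxy]benzyl}-2-(2,4-dimethoxyphenyl)-7-methoxy-4-[(E)-2-{4-[(TBS)oxy]phenyl}ethenyl]chroman
Conditions: TsOH·H2O (10 mol%), CH2Cl2, 0 °C → rt; Et3N quench
Reagents that add atoms: none
Why: Acid ionises the doubly donor-stabilised benzylic alcohol to a 2,4-dimethoxybenzyl cation that the ring A phenol captures in an SN1 cycloetherification to the six-membered ring, both carbinol epimers converging on (2R) because the chair-like closure and, as this electron-rich benzylic C2–O bond can re-ionise, the equilibrium both favour the all-equatorial 2,3-trans-3,4-trans chroman.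

**Step 9**
Reactants: 15 the bis-silyl chroman from step 8
Product: 16 caraganin C, 4-{[(2R,3R,4R)-2-(2,4-dimethoxyphenyl)-4-[(E)-2-(4-hydroxyphenyl)ethenyl]-7-methoxy-3,4-dihydro-2H-chromen-3-yl]methyl}phenol
Conditions: Bu4NF (2.4 equiv), AcOH (2.4 equiv), THF, 0 °C → rt
Reagents that add atoms: none
Why: Fluoride-induced desilylation of both aryl silyl ethers is driven by Si–F bond formation, and the AcOH buffer keeps the liberated phenols protonated so that the C2 benzylic ether, the styrene and the three stereocentres should be unaffected.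

**Compound list**

1 | 7-methoxycoumarin | COc1ccc2ccc(=O)oc2c1 | starting material
2 | 4-ethynylphenol | C#Cc1ccc(O)cc1 | starting material
3 | tert-butyl(4-ethynylphenoxy)dimethylsilane | C#Cc1ccc(O[Si](C)(C)C(C)(C)C)cc1 | intermediate
4 | 9-[(E)-2-{4-[(TBS)oxy]phenyl}ethenyl]-9-borabicyclo[3.3.1]nonane | CC(C)(C)[Si](C)(C)Oc1ccc(/C=C/B2C3CCCC2CCC3)cc1 | intermediate
5 | 4-[(TBS)oxy]benzaldehyde | O=Cc1ccc(O[Si](C)(C)C(C)(C)C)cc1 | starting material
6 | {4-[(TBS)oxy]phenyl}methanol | OCc1ccc(O[Si](C)(C)C(C)(C)C)cc1 | intermediate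
7 | [4-(bromomethyl)phenoxy](tert-butyl)dimethylsilane | BrCc1ccc(O[Si](C)(C)C(C)(C)C)cc1 | intermediate
8 | (4R)-2-(9-borabicyclo[3.3.1]nonan-9-yloxy)-7-methoxy-4-[(E)-2-{4-[(TBS)oxy]phenyl}ethenyl]-4H-chromene (boron enolate) | COc1ccc2c(c1)OC(OB3C4CCCC3CCC4)=C[C@H]2/C=C/c1ccc(O[Si](C)(C)C(C)(C)C)cc1 | intermediate
9 | lithium 9-butyl-9-{[(4R)-7-methoxy-4-[(E)-2-{4-[(TBS)oxy]phenyl}ethenyl]-4H-chromen-2-yl]oxy}-9-boranuidabicyclo[3.3.1]nonane (lithium borate enolate) | COc1ccc2c(c1)OC(O[B-]3(CCCC)C4CCCC3CCC4)=C[C@H]2/C=C/c1ccc(O[Si](C)(C)C(C)(C)C)cc1.[Li+] | intermediate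
10 | (3R,4R)-3-{4-[(TBS)oxy]benzyl}-7-methoxy-4-[(E)-2-{4-[(TBS)oxy]phenyl}ethenyl]chroman-2-one | COc1ccc2c(c1)OC(=O)[C@H](Cc1ccc(O[Si](C)(C)C(C)(C)C)cc1)[C@H]2/C=C/c1ccc(O[Si](C)(C)C(C)(C)C)cc1 | intermediate
11 | (3R,4R)-3-{4-[(TBS)oxy]benzyl}-7-methoxy-4-[(E)-2-{4-[(TBS)oxy]phenyl}ethenyl]chroman-2-ol (C2 anomers) | COc1ccc2c(c1)OC(O)[C@H](Cc1ccc(O[Si](C)(C)C(C)(C)C)cc1)[C@H]2/C=C/c1ccc(O[Si](C)(C)C(C)(C)C)cc1 | intermediate
12 | 1-bromo-2,4-dimethoxybenzene | COc1ccc(Br)c(OC)c1 | starting material
13 | 2,4-dimethoxyphenylmagnesium bromide | COc1ccc([Mg]Br)c(OC)c1 | intermediate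
14 | (2R,3R,4E)-2-{4-[(TBS)oxy]benzyl}-5-{4-[(TBS)oxy]phenyl}-1-(2,4-dimethoxyphenyl)-3-(2-hydroxy-4-methoxyphenyl)pent-4-en-1-ol (C1 epimers) | COc1ccc(c(OC)c1)C(O)[C@H](Cc1ccc(O[Si](C)(C)C(C)(C)C)cc1)[C@H](c1ccc(OC)cc1O)/C=C/c1ccc(O[Si](C)(C)C(C)(C)C)cc1 | intermediate
15 | (2R,3R,4R)-3-{4-[(TBS)oxy]benzyl}-2-(2,4-dimethoxyphenyl)-7-methoxy-4-[(E)-2-{4-[(TBS)oxy]phenyl}ethenyl]chroman | COc1ccc2c(c1)O[C@@H](c1ccc(OC)cc1OC)[C@H](Cc1ccc(O[Si](C)(C)C(C)(C)C)cc1)[C@H]2/C=C/c1ccc(O[Si](C)(C)C(C)(C)C)cc1 | intermediate
16 | caraganin C, (2R,3R,4R)-2-(2,4-dimethoxyphenyl)-3-(4-hydroxybenzyl)-4-[(E)-2-(4-hydroxyphenyl)ethenyl]-7-methoxychroman | COc1ccc2c(c1)O[C@@H](c1ccc(OC)cc1OC)[C@H](Cc1ccc(O)cc1)[C@H]2/C=C/c1ccc(O)cc1 | target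

**Step count.** Total: 9 steps. Longest linear sequence: 7 steps (steps 1, 2, 5, 6, 7, 8, 9; the bromide branch, steps 3, 4, 5–9, is equally long).

**Steps most likely to fail**

1. Step 5. What may go wrong: slow carbometallation of the electron-rich coumarin by the alkenylrhodium species; protonation of the rhodium or boron enolate by adventitious water before benzylation; incomplete C-alkylation of the borate; erosion of enantio- or trans-selectivity. Fallback (sets out from 3, 1 and 7; returns at 10): the three-component union is split into two separately controlled bond formations. Alkyne 3 would be hydroborated with catecholborane (neat, 70 °C) to 2-[(E)-2-{4-[(TBS)oxy]phenyl}ethenyl]-1,3,2-benzodioxaborole F1. F1 would be added to 1 under protic rhodium catalysis ([Rh(acac)(C2H4)2], (S)-5,5'-bis(diphenylphosphino)-4,4'-bi-1,3-benzodioxole, Et3N, dioxane/H2O, 60 °C), where hydrolysis of the rhodium enolate turns the catalyst over and no boron enolate is needed. This should give (4S)-7-methoxy-4-[(E)-2-{4-[(TBS)oxy]phenyl}ethenyl]chroman-2-one F2, which has the same spatial arrangement at C4 as 10; the descriptor differs only because C3 is still a methylene group. Deprotonation with LiN(SiMe3)2 in THF at −78 °C and alkylation of the lithium enolate with 7, anti to the C4 substituent, would then give 10.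

2. Step 8. What may go wrong: incomplete convergence on the 2,3-trans isomer; E1 loss of the C3 proton from the benzylic cation with scrambling of C3 on re-protonation; acid-induced reaction of the electron-rich styrene. A hydride reduction of the cyclic hemiketal was not chosen for this bond, since axial hydride delivery anti to a pseudoaxial C3 substituent would be expected to favour the 2,3-cis isomer. Fallback (sets out from 14; returns at 15): closure without a cation. The carbinol epimers of 14 would be separated by chromatography, and (1S,2R,3R,4E)-2-{4-[(TBS)oxy]benzyl}-5-{4-[(TBS)oxy]phenyl}-1-(2,4-dimethoxyphenyl)-3-(2-hydroxy-4-methoxyphenyl)pent-4-en-1-ol F3 would be cyclised under Mitsunobu conditions (PPh3, DIAD, THF, 0 °C). The phenol should displace the activated carbinol oxygen with inversion to give the (2R) chroman 15. The (1R)-epimer would be kept for the acid-mediated closure.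

3. Step 7. What may go wrong: enolisation of the ring-opened, α-branched aldehyde by the basic aryl Grignard reagent, which would epimerise C3; sluggish addition to the hindered carbonyl group. Fallback (sets out from 10; returns at 14; step 6 is bypassed): acylation in place of aldehyde addition. Lactone 10 would be treated with 13 (1.1 equiv, THF, −78 °C) to give (2R,3R,4E)-2-{4-[(TBS)oxy]benzyl}-5-{4-[(TBS)oxy]phenyl}-1-(2,4-dimethoxyphenyl)-3-(2-hydroxy-4-methoxyphenyl)pent-4-en-1-one F4, which is in equilibrium with its cyclic hemiketal and whose hindered, electron-rich carbonyl group should resist a second addition. F4 would then be reduced with NaBH4 (THF/MeOH, 0 °C) to 14.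

**Further compounds**

F1 | step 5 | 2-[(E)-2-{4-[(TBS)oxy]phenyl}ethenyl]-1,3,2-benzodioxaborole | CC(C)(C)[Si](C)(C)Oc1ccc(/C=C/B2Oc3ccccc3O2)cc1
F2 | step 5 | (4S)-7-methoxy-4-[(E)-2-{4-[(TBS)oxy]phenyl}ethenyl]chroman-2-one | COc1ccc2c(c1)OC(=O)C[C@H]2/C=C/c1ccc(O[Si](C)(C)C(C)(C)C)cc1
F3 | step 8 | (1S,2R,3R,4E)-2-{4-[(TBS)oxy]benzyl}-5-{4-[(TBS)oxy]phenyl}-1-(2,4-dimethoxyphenyl)-3-(2-hydroxy-4-methoxyphenyl)pent-4-en-1-ol | O[C@H](c1ccc(OC)cc1OC)[C@H](Cc1ccc(O[Si](C)(C)C(C)(C)C)cc1)[C@H](c1ccc(OC)cc1O)/C=C/c1ccc(O[Si](C)(C)C(C)(C)C)cc1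
F4 | step 7 | (2R,3R,4E)-2-{4-[(TBS)oxy]benzyl}-5-{4-[(TBS)oxy]phenyl}-1-(2,4-dimethoxyphenyl)-3-(2-hydroxy-4-methoxyphenyl)pent-4-en-1-one | COc1ccc(c(OC)c1)C(=O)[C@H](Cc1ccc(O[Si](C)(C)C(C)(C)C)cc1)[C@H](c1ccc(OC)cc1O)/C=C/c1ccc(O[Si](C)(C)C(C)(C)C)cc1
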